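**Assumption:** the single stereocentre (piperidine C-2, written [C@H] in the SMILES) is R, and the target is wanted as the neutral free base.

## Retrosynthetic overview

1. Ring C (the pyranone) is formed last, by acid cyclodehydration of a 1-aryl-3-phenylpropane-1,3-dione whose two MOM ethers are cleaved in the same pot.
2. Key C–C bond: C2–C3 of that diketone, from an intermolecular crossed Claisen condensation of the aryl methyl ketone with methyl benzoate.
3. The acetyl group comes from ortho-lithiation of a symmetric 2,6-bis(MOM-oxy)-4-methoxyphenyl piperidine. The oxygen that ends up ortho to the acyl group becomes O-1; the other becomes the 7-OH, so no selective protection is needed.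
4. The piperidine ring is formed first: Ellman addition of 4-chlorobutylmagnesium bromide to the (S)-tert-butanesulfinyl aldimine sets C-2 as R, then N-alkylative ring closure.
5. The aldehyde comes from 5-methoxyresorcinol by bis-MOM protection and lithiation/formylation.

## Route

Step 1
Reactants: 1 5-methoxybenzene-1,3-diol (5-methoxyresorcinol)
Product: 2 1-methoxy-3,5-bis(methoxymethoxy)benzene
Conditions: NaH, MOMCl, DMF, 0 °C → rt
Reagents that add atoms: chloromethyl methyl ether (MOMCl), COCCl
Why: Williamson-type O-alkylation of both phenoxides with the hard electrophile MOMCl gives the base-stable, lithiation-directing bis-acetal.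

Step 2
Reactants: 2 1-methoxy-3,5-bis(methoxymethoxy)benzene
Product: 4 4-methoxy-2,6-bis(methoxymethoxy)benzaldehyde, via aryllithium 3 (not isolated)
Conditions: n-BuLi, TMEDA, THF, 0 °C; DMF, 0 °C → rt; then H2O
Reagents that add atoms: N,N-dimethylformamide, CN(C)C=O
Why: Directed ortho-metalation removes the proton flanked by the two chelating OMOM groups in preference to those next to OMe, and the aryllithium is formylated by DMF.

Step 3
Reactants: 4 4-methoxy-2,6-bis(methoxymethoxy)benzaldehyde; 5 (S)-2-methylpropane-2-sulfinamide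
Product: 6 (S)-N-[(E)-[4-methoxy-2,6-bis(methoxymethoxy)phenyl]methylidene]-2-methylpropane-2-sulfinamide
Conditions: Ti(OEt)4, THF, 65 °C
Reagents that add atoms: none
Why: Ellman imine condensation, in which Ti(OEt)4 acts as Lewis acid and water scavenger, gives the (E)-N-sulfinyl aldimine without touching the sulfur stereocentre.

Step 4
Reactants: 7 1-bromo-4-chlorobutane
Product: 8 (4-chlorobutyl)magnesium bromide (ether solution, titrated and used directly)
Conditions: Mg turnings, cat. iodine (I2), Et2O, reflux
Reagents that add atoms: magnesium, [Mg]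
Why: Grignard formation by insertion of Mg into the weaker C–Br bond leaves the C–Cl bond intact.

Step 5
Reactants: 6 the N-sulfinyl aldimine; 8 (4-chlorobutyl)magnesium bromide
Product: 9 (S)-N-[(1R)-5-chloro-1-[4-methoxy-2,6-bis(methoxymethoxy)phenyl]pentyl]-2-methylpropane-2-sulfinamide
Conditions: CH2Cl2, −48 °C → rt; then H2O; chromatography to remove the minor diastereomer
Reagents that add atoms: none
Why: Ellman 1,2-addition of a Grignard reagent to an N-tert-butanesulfinyl aldimine in a non-coordinating solvent, in which Mg bound to the sulfinyl oxygen delivers the alkyl group through a six-membered chair transition state to the Re face of the (S)-sulfinyl imine and so sets the new stereocentre as R.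

Step 6
Reactants: 9 the δ-chloro sulfinamide
Product: 10 (2R)-1-[(S)-tert-butylsulfinyl]-2-[4-methoxy-2,6-bis(methoxymethoxy)phenyl]piperidine
Conditions: NaH, DMF, 0 °C → rt
Reagents that add atoms: none
Why: Intramolecular SN2 N-alkylation (6-exo-tet) of the sulfinamide anion by the primary chloride closes the piperidine ring without touching the stereocentre.

Step 7
Reactants: 10 the N-sulfinyl piperidine
Product: 11 (2R)-2-[4-methoxy-2,6-bis(methoxymethoxy)phenyl]piperidine
Conditions: HCl (4 M in dioxane, 2.2 equiv), MeOH, 0 °C, 20 min; then cold aq. NaOH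
Reagents that add atoms: none
Why: Acid methanolysis of the sulfinamide S–N bond is complete within minutes at 0 °C with about two equivalents of HCl, conditions under which aryl MOM ethers cleave only slowly, so the secondary amine is freed with both acetals intact.

Step 8
Reactants: 11 the secondary piperidine
Product: 13 (2R)-2-[4-methoxy-2,6-bis(methoxymethoxy)phenyl]-1-methylpiperidine, via iminium ion 12 (not isolated)
Conditions: 37% aq. HCHO, NaBH(OAc)3, ClCH2CH2Cl, rt
Reagents that add atoms: formaldehyde, C=O
Why: Reductive amination (iminium formation with formaldehyde, then hydride transfer from NaBH(OAc)3) methylates nitrogen once and cannot over-alkylate to an ammonium salt.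

Step 9
Reactants: 13 the N-methylpiperidine; 14 N-methoxy-N-methylacetamide
Product: 16 1-[6-methoxy-2,4-bis(methoxymethoxy)-3-[(2R)-1-methylpiperidin-2-yl]phenyl]ethan-1-one, via aryllithium 15 (not isolated)
Conditions: n-BuLi, THF, 0 °C; then 14, −78 → 0 °C; then H2O
Reagents that add atoms: none
Why: Directed ortho-metalation between OMOM and OMe (the two free ring positions are equivalent, so only one regioisomer can form) followed by acyl substitution on the Weinreb amide, whose chelated tetrahedral intermediate stops at the ketone.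

Step 10
Reactants: 16 the aryl methyl ketone; 17 methyl benzoate
Product: 18 1-[6-methoxy-2,4-bis(methoxymethoxy)-3-[(2R)-1-methylpiperidin-2-yl]phenyl]-3-phenylpropane-1,3-dione
Conditions: NaH, THF, reflux; then AcOH to pH 7
Reagents that add atoms: none
Why: Crossed Claisen condensation of the ketone sodium enolate with non-enolisable methyl benzoate is driven by deprotonation of the 1,3-diketone formed, while the tertiary amine, the MOM ethers and the non-acidic stereocentre are inert to NaH.

Step 11
Reactants: 18 the bis-MOM diketone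
Product: 20 7-hydroxy-5-methoxy-8-[(2R)-1-methylpiperidin-2-yl]-2-phenyl-4H-chromen-4-one (CNP0152057.1), via dihydroxy diketone 19 (not isolated)
Conditions: conc. aq. HCl, MeOH, 55 °C; then aq. NaHCO3 to pH 8
Reagents that add atoms: none
Why: Acid-catalysed acetal cleavage frees both phenols, and the hydroxyl ortho to the acyl group then adds to the benzoyl carbonyl and loses water (cyclodehydration to the chromen-4-one), whereas the para hydroxyl cannot cyclise and stays as the 7-OH, the protonated amine being configurationally stable at this temperature.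

## Compound list

1 | 5-methoxybenzene-1,3-diol | COc1cc(O)cc(O)c1 | starting material
2 | 1-methoxy-3,5-bis(methoxymethoxy)benzene | COCOc1cc(OC)cc(OCOC)c1 | intermediate
3 | [4-methoxy-2,6-bis(methoxymethoxy)phenyl]lithium | [Li]c1c(OCOC)cc(OC)cc1OCOC | intermediate (not isolated)
4 | 4-methoxy-2,6-bis(methoxymethoxy)benzaldehyde | COCOc1cc(OC)cc(OCOC)c1C=O | intermediate
5 | (S)-2-methylpropane-2-sulfinamide | CC(C)(C)[S@](=O)N | starting material
6 | (S)-N-[(E)-[4-methoxy-2,6-bis(methoxymethoxy)phenyl]methylidene]-2-methylpropane-2-sulfinamide | COCOc1cc(OC)cc(OCOC)c1/C=N/[S@@](=O)C(C)(C)C | intermediate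
7 | 1-bromo-4-chlorobutane | ClCCCCBr | starting material
8 | (4-chlorobutyl)magnesium bromide | ClCCCC[Mg]Br | intermediate
9 | (S)-N-[(1R)-5-chloro-1-[4-methoxy-2,6-bis(methoxymethoxy)phenyl]pentyl]-2-methylpropane-2-sulfinamide | COCOc1cc(OC)cc(OCOC)c1[C@@H](CCCCCl)N[S@@](=O)C(C)(C)C | intermediate
10 | (2R)-1-[(S)-tert-butylsulfinyl]-2-[4-methoxy-2,6-bis(methoxymethoxy)phenyl]piperidine | COCOc1cc(OC)cc(OCOC)c1[C@H]2CCCCN2[S@@](=O)C(C)(C)C | intermediate
11 | (2R)-2-[4-methoxy-2,6-bis(methoxymethoxy)phenyl]piperidine | COCOc1cc(OC)cc(OCOC)c1[C@H]2CCCCN2 | intermediate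
12 | (2R)-2-[4-methoxy-2,6-bis(methoxymethoxy)phenyl]-1-methylidenepiperidin-1-ium | COCOc1cc(OC)cc(OCOC)c1[C@H]2CCCC[N+]2=C | intermediate (not isolated)
13 | (2R)-2-[4-methoxy-2,6-bis(methoxymethoxy)phenyl]-1-methylpiperidine | COCOc1cc(OC)cc(OCOC)c1[C@H]2CCCCN2C | intermediate
14 | N-methoxy-N-methylacetamide | CON(C)C(C)=O | starting material
15 | [6-methoxy-2,4-bis(methoxymethoxy)-3-[(2R)-1-methylpiperidin-2-yl]phenyl]lithium | [Li]c1c(OC)cc(OCOC)c([C@H]2CCCCN2C)c1OCOC | intermediate (not isolated)
16 | 1-[6-methoxy-2,4-bis(methoxymethoxy)-3-[(2R)-1-methylpiperidin-2-yl]phenyl]ethan-1-one | CC(=O)c1c(OC)cc(OCOC)c([C@H]2CCCCN2C)c1OCOC | intermediate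
17 | methyl benzoate | COC(=O)c1ccccc1 | starting material
18 | 1-[6-methoxy-2,4-bis(methoxymethoxy)-3-[(2R)-1-methylpiperidin-2-yl]phenyl]-3-phenylpropane-1,3-dione | O=C(CC(=O)c1ccccc1)c1c(OC)cc(OCOC)c([C@H]2CCCCN2C)c1OCOC | intermediate
19 | 1-[2,4-dihydroxy-6-methoxy-3-[(2R)-1-methylpiperidin-2-yl]phenyl]-3-phenylpropane-1,3-dione | O=C(CC(=O)c1ccccc1)c1c(OC)cc(O)c([C@H]2CCCCN2C)c1O | intermediate (not isolated)
20 | 7-hydroxy-5-methoxy-8-[(2R)-1-methylpiperidin-2-yl]-2-phenyl-4H-chromen-4-one | COc1cc(O)c([C@H]2CCCCN2C)c2oc(-c3ccccc3)cc(=O)c12 | target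

## Step count and risks

Total step count: 11. Longest linear sequence: 10 steps (steps 1–3 and 5–11); step 4 is a one-step side branch.

**Step 5 (Grignard addition to the aldimine).** The aldimine is hindered and electron-rich, and its two ortho acetal oxygens can compete with the sulfinyl oxygen for magnesium. Conversion and diastereoselectivity may therefore suffer. The fallback sets out from 6 and comes back at 10, building the ring by allylation and ring-closing metathesis instead of with a chloroalkyl Grignard reagent. Barbier allylation of 6 with allyl bromide and indium powder (THF, 60 °C) attacks the same Re face and gives (S)-N-[(1R)-1-[4-methoxy-2,6-bis(methoxymethoxy)phenyl]but-3-en-1-yl]-2-methylpropane-2-sulfinamide F1. N-allylation (LiHMDS, allyl bromide, DMF, 0 °C) gives (S)-N-[(1R)-1-[4-methoxy-2,6-bis(methoxymethoxy)phenyl]but-3-en-1-yl]-2-methyl-N-(prop-2-en-1-yl)propane-2-sulfinamide F2. Ring-closing metathesis with second-generation Grubbs catalyst RuCl2(=CHPh)(PCy3)(H2IMes) (CH2Cl2, 40 °C) gives (2R)-1-[(S)-tert-butylsulfinyl]-2-[4-methoxy-2,6-bis(methoxymethoxy)phenyl]-1,2,3,6-tetrahydropyridine F3. Reduction of the ring alkene with diimide (TsNHNH2, NaOAc, aq. DME, 80 °C) or H2 over PtO2 then gives 10. In either variant the configuration and ee should be confirmed at 13 (chiral HPLC against the racemate, or X-ray of a salt).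

**Step 9 (lithiation and acetylation).** The aryllithium is hindered and may deprotonate the Weinreb amide instead of adding to it, returning 13. The fallback sets out from 13 and comes back at 16, using carbonyl addition and oxidation instead of acyl substitution. Aryllithium 15, generated as before, is trapped with acetaldehyde (THF, −78 °C) to give 1-[6-methoxy-2,4-bis(methoxymethoxy)-3-[(2R)-1-methylpiperidin-2-yl]phenyl]ethan-1-ol F4 as a mixture of carbinol epimers. Oxidation of this benzylic alcohol with MnO2 (CH2Cl2, rt) gives 16.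

**Step 10 (crossed Claisen condensation).** The ketone is flanked by two ortho substituents, and low conversion or O-benzoylation is possible. The fallback sets out from 16 and comes back at 20, replacing the diketone route by an aldol and oxidative cyclisation end-game. Claisen–Schmidt aldol condensation of 16 with benzaldehyde (KOH, EtOH, rt) gives (2E)-1-[6-methoxy-2,4-bis(methoxymethoxy)-3-[(2R)-1-methylpiperidin-2-yl]phenyl]-3-phenylprop-2-en-1-one F5. Acetal cleavage (HCl, MeOH, 40 °C) gives (2E)-1-[2,4-dihydroxy-6-methoxy-3-[(2R)-1-methylpiperidin-2-yl]phenyl]-3-phenylprop-2-en-1-one F6, kept as its hydrochloride to shield the amine. Oxidative cyclisation with catalytic iodine (I2) in DMSO at 120 °C then gives 20.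

## Further compounds

F1 | step 5 | (S)-N-[(1R)-1-[4-methoxy-2,6-bis(methoxymethoxy)phenyl]but-3-en-1-yl]-2-methylpropane-2-sulfinamide | COCOc1cc(OC)cc(OCOC)c1[C@@H](CC=C)N[S@@](=O)C(C)(C)C
F2 | step 5 | (S)-N-[(1R)-1-[4-methoxy-2,6-bis(methoxymethoxy)phenyl]but-3-en-1-yl]-2-methyl-N-(prop-2-en-1-yl)propane-2-sulfinamide | COCOc1cc(OC)cc(OCOC)c1[C@@H](CC=C)N(CC=C)[S@@](=O)C(C)(C)C
F3 | step 5 | (2R)-1-[(S)-tert-butylsulfinyl]-2-[4-methoxy-2,6-bis(methoxymethoxy)phenyl]-1,2,3,6-tetrahydropyridine | COCOc1cc(OC)cc(OCOC)c1[C@H]2CC=CCN2[S@@](=O)C(C)(C)C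
F4 | step 9 | 1-[6-methoxy-2,4-bis(methoxymethoxy)-3-[(2R)-1-methylpiperidin-2-yl]phenyl]ethan-1-ol | CC(O)c1c(OC)cc(OCOC)c([C@H]2CCCCN2C)c1OCOC
F5 | step 10 | (2E)-1-[6-methoxy-2,4-bis(methoxymethoxy)-3-[(2R)-1-methylpiperidin-2-yl]phenyl]-3-phenylprop-2-en-1-one | O=C(/C=C/c1ccccc1)c1c(OC)cc(OCOC)c([C@H]2CCCCN2C)c1OCOC
F6 | step 10 | (2E)-1-[2,4-dihydroxy-6-methoxy-3-[(2R)-1-methylpiperidin-2-yl]phenyl]-3-phenylprop-2-en-1-one | O=C(/C=C/c1ccccc1)c1c(OC)cc(O)c([C@H]2CCCCN2C)c1O
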